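Assumption: the target has no stereocentre and no stereogenic double bond (the prenyl alkene carries two identical methyl groups), so it is achiral and needs no enantiocontrol. The one stereocentre that appears on the way (the α-carbon of the β-keto ester from the Claisen step) is racemic and is destroyed on decarboxylation.

## Retrosynthetic overview

1. Target ⇒ its tris-MOM ether, deprotected last with mild acid; the 3'-prenyl group is carried in from the ring B fragment.
2. Ring C is the only ring built (rings A and B are bought as benzenes): 2-hydroxydeoxybenzoin + one carbon (C2) from Me2NCH(OMe)2.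
3. Deoxybenzoin C3–C4 bond ⇒ crossed Claisen condensation of the lithium enolate of the ring B allyl arylacetate with the ring A N-acylimidazole, then removal of both allyl groups by zerovalent palladium with decarboxylation.
4. Ring B arylacetate ⇒ 5-methoxyresorcinol bis-MOM ether by two directed ortho-lithiations (oxirane between the two OMOM groups, then prenyl bromide at the symmetric remaining position), then oxidation of CH2CH2OH to CH2CO2-allyl.
5. Ring A acyl donor ⇒ methyl 2,4-dihydroxybenzoate (4-O-MOM, 2-O-allyl, saponification, CDI).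

## Route

Step 1
Reactants: 1 5-methoxyresorcinol (5-methoxybenzene-1,3-diol)
Product: 2 1-methoxy-3,5-bis(methoxymethoxy)benzene
Conditions: NaH (2.4 equiv), MOMCl (2.4 equiv), DMF, 0 °C to rt
Reagents that add atoms: chloromethyl methyl ether (MOMCl), COCCl
Why: Williamson-type O-alkylation of both phenoxides gives the bis-MOM ether, whose acetal oxygens direct the later lithiations.

Step 2
Reactants: 2 1-methoxy-3,5-bis(methoxymethoxy)benzene
Product: 4 2-[4-methoxy-2,6-bis(methoxymethoxy)phenyl]ethan-1-ol, via aryllithium 3 (not isolated)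
Conditions: n-BuLi (1.1 equiv), TMEDA, THF, 0 °C; oxirane (2.9 M in THF, 1.5 equiv), 0 °C to rt; H2O
Reagents that add atoms: oxirane (ethylene oxide), C1CO1
Why: Directed ortho-metalation occurs at the carbon flanked by the two chelating OMOM groups, and the aryllithium opens oxirane by SN2 to install the two-carbon arm.

Step 3
Reactants: 4 2-[4-methoxy-2,6-bis(methoxymethoxy)phenyl]ethan-1-ol
Product: 5 tert-butyl{2-[4-methoxy-2,6-bis(methoxymethoxy)phenyl]ethoxy}dimethylsilane
Conditions: TBSCl (1.2 equiv), imidazole (2.5 equiv), DMF, rt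
Reagents that add atoms: tert-butyldimethylsilyl chloride, CC(C)(C)[Si](C)(C)Cl
Why: Silylation masks the acidic primary OH so that the second lithiation needs only one equivalent of base and the alkoxide cannot be O-prenylated.

Step 4
Reactants: 5 tert-butyl{2-[4-methoxy-2,6-bis(methoxymethoxy)phenyl]ethoxy}dimethylsilane
Product: 7 tert-butyl{2-[4-methoxy-2,6-bis(methoxymethoxy)-3-(3-methylbut-2-en-1-yl)phenyl]ethoxy}dimethylsilane, via aryllithium 6 (not isolated)
Conditions: n-BuLi (1.2 equiv), TMEDA, THF, 0 °C; CuI (10 mol%), prenyl bromide (1.3 equiv), −78 °C to rt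
Reagents that add atoms: prenyl bromide (1-bromo-3-methylbut-2-ene), CC(C)=CCBr
Why: The two remaining ring positions are equivalent by symmetry and each lies between OMOM and OMe, so directed ortho-metalation followed by copper-catalysed SN2 allylic substitution gives a single linear-prenyl regioisomer.

Step 5
Reactants: 7 tert-butyl{2-[4-methoxy-2,6-bis(methoxymethoxy)-3-(3-methylbut-2-en-1-yl)phenyl]ethoxy}dimethylsilane
Product: 8 2-[4-methoxy-2,6-bis(methoxymethoxy)-3-(3-methylbut-2-en-1-yl)phenyl]ethan-1-ol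
Conditions: Bu4NF (1.2 equiv), THF, 0 °C to rt
Reagents that add atoms: none
Why: Fluoride-driven desilylation frees the primary alcohol without touching MOM ethers or the prenyl group.

Step 6
Reactants: 8 2-[4-methoxy-2,6-bis(methoxymethoxy)-3-(3-methylbut-2-en-1-yl)phenyl]ethan-1-ol
Product: 9 2-[4-methoxy-2,6-bis(methoxymethoxy)-3-(3-methylbut-2-en-1-yl)phenyl]acetaldehyde
Conditions: Dess–Martin periodinane (1.3 equiv), NaHCO3, CH2Cl2, 0 °C to rt; crude used at once
Reagents that add atoms: none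
Why: Dess–Martin oxidation stops cleanly at the aldehyde under buffered, near-neutral conditions that leave the alkene, the electron-rich arene and the acetals alone.

Step 7
Reactants: 9 2-[4-methoxy-2,6-bis(methoxymethoxy)-3-(3-methylbut-2-en-1-yl)phenyl]acetaldehyde
Product: 10 2-[4-methoxy-2,6-bis(methoxymethoxy)-3-(3-methylbut-2-en-1-yl)phenyl]acetic acid
Conditions: NaClO2 (3 equiv), NaH2PO4 (4 equiv), 2-methyl-2-butene (20 equiv), t-BuOH/H2O, 0 °C to rt
Reagents that add atoms: sodium chlorite, [Na+].[O-]Cl=O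
Why: Pinnick oxidation converts the aldehyde to the acid at pH about 4, and the large excess of 2-methyl-2-butene scavenges HOCl before it can attack the prenyl group or the arene.

Step 8
Reactants: 10 2-[4-methoxy-2,6-bis(methoxymethoxy)-3-(3-methylbut-2-en-1-yl)phenyl]acetic acid
Product: 11 prop-2-en-1-yl 2-[4-methoxy-2,6-bis(methoxymethoxy)-3-(3-methylbut-2-en-1-yl)phenyl]acetate
Conditions: allyl bromide (1.3 equiv), K2CO3 (1.5 equiv), DMF, rt
Reagents that add atoms: allyl bromide, C=CCBr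
Why: SN2 alkylation of the carboxylate gives an allyl ester that can later be removed under neutral conditions by zerovalent palladium.

Step 9
Reactants: 12 methyl 2,4-dihydroxybenzoate
Product: 13 methyl 2-hydroxy-4-(methoxymethoxy)benzoate
Conditions: MOMCl (1.1 equiv), K2CO3 (1.5 equiv), acetone, 0 °C to rt
Reagents that add atoms: chloromethyl methyl ether (MOMCl), COCCl
Why: Selective Williamson-type O-alkylation of the 4-OH works because the 2-OH is hydrogen-bonded to the ester carbonyl and much less nucleophilic.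

Step 10
Reactants: 13 methyl 2-hydroxy-4-(methoxymethoxy)benzoate
Product: 14 methyl 4-(methoxymethoxy)-2-(prop-2-en-1-yloxy)benzoate
Conditions: allyl bromide (1.5 equiv), K2CO3 (2 equiv), DMF, 60 °C
Reagents that add atoms: allyl bromide, C=CCBr
Why: Williamson etherification under forcing conditions caps the chelated 2-OH with a group orthogonal to MOM.

Step 11
Reactants: 14 methyl 4-(methoxymethoxy)-2-(prop-2-en-1-yloxy)benzoate
Product: 15 4-(methoxymethoxy)-2-(prop-2-en-1-yloxy)benzoic acid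
Conditions: LiOH (3 equiv), THF/MeOH/H2O, 50 °C; then 1 M HCl to pH 4, 0 °C
Reagents that add atoms: lithium hydroxide (its oxygen ends in the CO2H group), [Li+].[OH-]
Why: Saponification of the methyl ester leaves the base-stable MOM and allyl ethers intact, and the brief cold acidification to pH 4 does not cleave the MOM ether.

Step 12
Reactants: 15 4-(methoxymethoxy)-2-(prop-2-en-1-yloxy)benzoic acid
Product: 16 (1H-imidazol-1-yl)[4-(methoxymethoxy)-2-(prop-2-en-1-yloxy)phenyl]methanone
Conditions: CDI (1.15 equiv), CH2Cl2, rt; quick cold-water wash, dry, concentrate, use at once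
Reagents that add atoms: 1,1'-carbonyldiimidazole (CDI), O=C(n1ccnc1)n1ccnc1
Why: Staab activation gives a reactive acyl donor under neutral conditions (no HCl, so the MOM ether survives), needed because the electron-rich methyl ester is a poor Claisen acceptor.

Step 13
Reactants: 11 prop-2-en-1-yl 2-[4-methoxy-2,6-bis(methoxymethoxy)-3-(3-methylbut-2-en-1-yl)phenyl]acetate; 16 (1H-imidazol-1-yl)[4-(methoxymethoxy)-2-(prop-2-en-1-yloxy)phenyl]methanone
Product: 18 prop-2-en-1-yl 3-[4-(methoxymethoxy)-2-(prop-2-en-1-yloxy)phenyl]-2-[4-methoxy-2,6-bis(methoxymethoxy)-3-(3-methylbut-2-en-1-yl)phenyl]-3-oxopropanoate (racemic at C2), via lithium ester enolate 17 (not isolated)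
Conditions: LiN(SiMe3)2 (2.2 equiv), THF, −78 °C; then 16 (1.1 equiv) in THF, −78 to −30 °C; AcOH (2.5 equiv) quench
Reagents that add atoms: none
Why: Crossed Claisen condensation (C-acylation of the preformed ester enolate by the non-enolisable acyl imidazole) forms the C3–C4 bond, the second equivalent of base traps the more acidic β-keto ester, and the new stereocentre is racemic and removed in the next step.

Step 14
Reactants: 18 prop-2-en-1-yl 3-[4-(methoxymethoxy)-2-(prop-2-en-1-yloxy)phenyl]-2-[4-methoxy-2,6-bis(methoxymethoxy)-3-(3-methylbut-2-en-1-yl)phenyl]-3-oxopropanoate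
Product: 20 1-[2-hydroxy-4-(methoxymethoxy)phenyl]-2-[4-methoxy-2,6-bis(methoxymethoxy)-3-(3-methylbut-2-en-1-yl)phenyl]ethan-1-one, via beta-keto acid 19 (not isolated)
Conditions: Pd(PPh3)4 (5 mol%), morpholine (10 equiv), THF, rt to 45 °C
Reagents that add atoms: none
Why: Tsuji–Trost deallylation by zerovalent palladium (π-allyl capture by morpholine) cleaves both the allyl ester and the allyl aryl ether, and the resulting β-keto acid decarboxylates spontaneously, while the prenyl group, which has no allylic leaving group, is inert.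

Step 15
Reactants: 20 1-[2-hydroxy-4-(methoxymethoxy)phenyl]-2-[4-methoxy-2,6-bis(methoxymethoxy)-3-(3-methylbut-2-en-1-yl)phenyl]ethan-1-one
Product: 22 7-(methoxymethoxy)-3-[4-methoxy-2,6-bis(methoxymethoxy)-3-(3-methylbut-2-en-1-yl)phenyl]-4H-chromen-4-one, via enaminone 21 (not isolated)
Conditions: Me2NCH(OMe)2 (3 equiv), toluene, 90 °C; then AcOH (cat.), 60 °C
Reagents that add atoms: N,N-dimethylformamide dimethyl acetal, COC(OC)N(C)C
Why: Condensation of the active methylene with the formamide acetal gives an enaminone that closes ring C by intramolecular oxa-Michael addition of the free 2-OH and loss of dimethylamine; the ring B oxygens are still protected, so no benzofuran can form.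

Step 16
Reactants: 22 7-(methoxymethoxy)-3-[4-methoxy-2,6-bis(methoxymethoxy)-3-(3-methylbut-2-en-1-yl)phenyl]-4H-chromen-4-one
Product: 23 3-[2,6-dihydroxy-4-methoxy-3-(3-methylbut-2-en-1-yl)phenyl]-7-hydroxy-4H-chromen-4-one (target, achiral)
Conditions: HCl (1.25 M in MeOH), rt to 40 °C, monitored; NaHCO3 quench
Reagents that add atoms: none
Why: Acid-catalysed acetal exchange with methanol removes all three MOM groups, and dilute acid at low temperature is used so the prenyl alkene is not protonated and does not cyclise onto the 2'-OH; no stereocentre has to be set.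

## Compound list

1 | 5-methoxyresorcinol (5-methoxybenzene-1,3-diol) | COc1cc(O)cc(O)c1 | starting material
2 | 1-methoxy-3,5-bis(methoxymethoxy)benzene | COCOc1cc(OC)cc(OCOC)c1 | intermediate
3 | [4-methoxy-2,6-bis(methoxymethoxy)phenyl]lithium | [Li]c1c(OCOC)cc(OC)cc1OCOC | intermediate
4 | 2-[4-methoxy-2,6-bis(methoxymethoxy)phenyl]ethan-1-ol | COCOc1cc(OC)cc(OCOC)c1CCO | intermediate
5 | tert-butyl{2-[4-methoxy-2,6-bis(methoxymethoxy)phenyl]ethoxy}dimethylsilane | COCOc1cc(OC)cc(OCOC)c1CCO[Si](C)(C)C(C)(C)C | intermediate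
6 | [3-(2-{[tert-butyl(dimethyl)silyl]oxy}ethyl)-6-methoxy-2,4-bis(methoxymethoxy)phenyl]lithium | [Li]c1c(OC)cc(OCOC)c(CCO[Si](C)(C)C(C)(C)C)c1OCOC | intermediate
7 | tert-butyl{2-[4-methoxy-2,6-bis(methoxymethoxy)-3-(3-methylbut-2-en-1-yl)phenyl]ethoxy}dimethylsilane | COCOc1cc(OC)c(CC=C(C)C)c(OCOC)c1CCO[Si](C)(C)C(C)(C)C | intermediate
8 | 2-[4-methoxy-2,6-bis(methoxymethoxy)-3-(3-methylbut-2-en-1-yl)phenyl]ethan-1-ol | COCOc1cc(OC)c(CC=C(C)C)c(OCOC)c1CCO | intermediate
9 | 2-[4-methoxy-2,6-bis(methoxymethoxy)-3-(3-methylbut-2-en-1-yl)phenyl]acetaldehyde | COCOc1cc(OC)c(CC=C(C)C)c(OCOC)c1CC=O | intermediate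
10 | 2-[4-methoxy-2,6-bis(methoxymethoxy)-3-(3-methylbut-2-en-1-yl)phenyl]acetic acid | COCOc1cc(OC)c(CC=C(C)C)c(OCOC)c1CC(=O)O | intermediate
11 | prop-2-en-1-yl 2-[4-methoxy-2,6-bis(methoxymethoxy)-3-(3-methylbut-2-en-1-yl)phenyl]acetate | COCOc1cc(OC)c(CC=C(C)C)c(OCOC)c1CC(=O)OCC=C | intermediate
12 | methyl 2,4-dihydroxybenzoate | COC(=O)c1ccc(O)cc1O | starting material
13 | methyl 2-hydroxy-4-(methoxymethoxy)benzoate | COCOc1ccc(C(=O)OC)c(O)c1 | intermediate
14 | methyl 4-(methoxymethoxy)-2-(prop-2-en-1-yloxy)benzoate | COCOc1ccc(C(=O)OC)c(OCC=C)c1 | intermediate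
15 | 4-(methoxymethoxy)-2-(prop-2-en-1-yloxy)benzoic acid | COCOc1ccc(C(=O)O)c(OCC=C)c1 | intermediate
16 | (1H-imidazol-1-yl)[4-(methoxymethoxy)-2-(prop-2-en-1-yloxy)phenyl]methanone | COCOc1ccc(C(=O)n2ccnc2)c(OCC=C)c1 | intermediate
17 | lithium enolate of 11: lithium 2-[4-methoxy-2,6-bis(methoxymethoxy)-3-(3-methylbut-2-en-1-yl)phenyl]-1-(prop-2-en-1-yloxy)ethen-1-olate | C=CCOC(O[Li])=Cc1c(OCOC)cc(OC)c(CC=C(C)C)c1OCOC | intermediate
18 | prop-2-en-1-yl 3-[4-(methoxymethoxy)-2-(prop-2-en-1-yloxy)phenyl]-2-[4-methoxy-2,6-bis(methoxymethoxy)-3-(3-methylbut-2-en-1-yl)phenyl]-3-oxopropanoate (racemic) | C=CCOC(=O)C(C(=O)c1ccc(OCOC)cc1OCC=C)c1c(OCOC)cc(OC)c(CC=C(C)C)c1OCOC | intermediate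
19 | 3-[2-hydroxy-4-(methoxymethoxy)phenyl]-2-[4-methoxy-2,6-bis(methoxymethoxy)-3-(3-methylbut-2-en-1-yl)phenyl]-3-oxopropanoic acid (racemic) | OC(=O)C(C(=O)c1ccc(OCOC)cc1O)c1c(OCOC)cc(OC)c(CC=C(C)C)c1OCOC | intermediate
20 | 1-[2-hydroxy-4-(methoxymethoxy)phenyl]-2-[4-methoxy-2,6-bis(methoxymethoxy)-3-(3-methylbut-2-en-1-yl)phenyl]ethan-1-one | COCOc1ccc(C(=O)Cc2c(OCOC)cc(OC)c(CC=C(C)C)c2OCOC)c(O)c1 | intermediate
21 | 3-(dimethylamino)-1-[2-hydroxy-4-(methoxymethoxy)phenyl]-2-[4-methoxy-2,6-bis(methoxymethoxy)-3-(3-methylbut-2-en-1-yl)phenyl]prop-2-en-1-one | CN(C)C=C(C(=O)c1ccc(OCOC)cc1O)c1c(OCOC)cc(OC)c(CC=C(C)C)c1OCOC | intermediate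
22 | 7-(methoxymethoxy)-3-[4-methoxy-2,6-bis(methoxymethoxy)-3-(3-methylbut-2-en-1-yl)phenyl]-4H-chromen-4-one | COCOc1ccc2c(c1)occ(-c1c(OCOC)cc(OC)c(CC=C(C)C)c1OCOC)c2=O | intermediate
23 | 3-[2,6-dihydroxy-4-methoxy-3-(3-methylbut-2-en-1-yl)phenyl]-7-hydroxy-4H-chromen-4-one (achiral) | COc1cc(O)c(-c2coc3cc(O)ccc3c2=O)c(O)c1CC=C(C)C | target

## Step count and risks

Total step count: 16. Longest linear sequence: 12 steps (steps 1–8, then 13–16); the ring A branch (steps 9–12) is 4 steps.

Three steps most likely to fail: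

Step 2. Risk: the oxirane opening by the hindered 2,6-dioxygenated aryllithium may be sluggish, or a minor regioisomer from lithiation between OMOM and OMe may be hard to remove from the oily alcohol. The fallback builds the two-carbon arm by formylation, olefination and hydroboration. It sets out from 2: aryllithium 3 is quenched with DMF to give 4-methoxy-2,6-bis(methoxymethoxy)benzaldehyde F1, which can be purified by crystallisation. Wittig methylenation with Ph3P=CH2 (from Ph3PCH3Br and KOt-Bu, THF) gives 2-ethenyl-5-methoxy-1,3-bis(methoxymethoxy)benzene F2. Anti-Markovnikov hydroboration with 9-BBN followed by NaOH/H2O2 then comes back to the route at 4.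

Step 13. Risk: the crossed Claisen joins a doubly ortho-substituted arylacetate enolate to an ortho-substituted, electron-rich acyl donor, so C-acylation may be slow. The fallback forms the same bond by aldol addition to a far more electrophilic aldehyde, followed by oxidation. It sets out from 14 (and 11): i-Bu2AlH reduction of 14 gives [4-(methoxymethoxy)-2-(prop-2-en-1-yloxy)phenyl]methanol F3, and MnO2 oxidation gives 4-(methoxymethoxy)-2-(prop-2-en-1-yloxy)benzaldehyde F4. Addition of F4 to the lithium enolate 17 at −78 °C gives the aldol adduct prop-2-en-1-yl 3-hydroxy-3-[4-(methoxymethoxy)-2-(prop-2-en-1-yloxy)phenyl]-2-[4-methoxy-2,6-bis(methoxymethoxy)-3-(3-methylbut-2-en-1-yl)phenyl]propanoate F5 as a mixture of racemic diastereomers. Dess–Martin oxidation of the secondary alcohol comes back to the route at 18.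

Step 16. Risk: acid may cyclise the prenyl group onto the freed 2'-OH (dimethylchroman) or add HCl/MeOH across the alkene. The fallback carries an acid-stable allyl group through the whole sequence and makes the prenyl group last by olefin cross-metathesis. It sets out from 5 and repeats the operations of steps 4–8 and 13–16 on the allyl series:
- aryllithium 6 is quenched with allyl bromide (CuI cat.) to give the 3-allyl silyl ether F6;
- Bu4NF gives the 3-allyl arylethanol F7;
- Dess–Martin oxidation gives the 3-allyl arylacetaldehyde F8;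
- Pinnick oxidation gives the 3-allyl arylacetic acid F9;
- allyl bromide/K2CO3 gives the allyl 3-allylarylacetate F10;
- LiN(SiMe3)2 gives the 3-allyl lithium ester enolate F11, which is acylated by 16 to the 3'-allyl beta-keto ester F12;
- Pd(PPh3)4/morpholine gives, through the 3'-allyl beta-keto acid F13, the 3'-allyl deoxybenzoin F14 (a C-allyl group has no leaving group and is inert to zerovalent palladium);
- Me2NCH(OMe)2 gives, through the 3'-allyl enaminone F15, the 3'-allyl tris-MOM isoflavone F16;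
- methanolic HCl, now free to be pushed, gives the 3'-allyl trihydroxyisoflavone F17;
- cross-metathesis of F17 with a large excess of 2-methyl-2-butene and second-generation Grubbs catalyst (5 mol%, CH2Cl2 with a little THF, 40 °C) converts allyl into prenyl and comes back to the route at the target 23.

## Further compounds

F1 | step 2 | 4-methoxy-2,6-bis(methoxymethoxy)benzaldehyde | COCOc1cc(OC)cc(OCOC)c1C=O
F2 | step 2 | 2-ethenyl-5-methoxy-1,3-bis(methoxymethoxy)benzene | COCOc1cc(OC)cc(OCOC)c1C=C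
F3 | step 13 | [4-(methoxymethoxy)-2-(prop-2-en-1-yloxy)phenyl]methanol | COCOc1ccc(CO)c(OCC=C)c1
F4 | step 13 | 4-(methoxymethoxy)-2-(prop-2-en-1-yloxy)benzaldehyde | COCOc1ccc(C=O)c(OCC=C)c1
F5 | step 13 | prop-2-en-1-yl 3-hydroxy-3-[4-(methoxymethoxy)-2-(prop-2-en-1-yloxy)phenyl]-2-[4-methoxy-2,6-bis(methoxymethoxy)-3-(3-methylbut-2-en-1-yl)phenyl]propanoate (racemic diastereomer mixture) | C=CCOC(=O)C(C(O)c1ccc(OCOC)cc1OCC=C)c1c(OCOC)cc(OC)c(CC=C(C)C)c1OCOC
F6 | step 16 | tert-butyl{2-[4-methoxy-2,6-bis(methoxymethoxy)-3-(prop-2-en-1-yl)phenyl]ethoxy}dimethylsilane | COCOc1cc(OC)c(CC=C)c(OCOC)c1CCO[Si](C)(C)C(C)(C)C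
F7 | step 16 | 2-[4-methoxy-2,6-bis(methoxymethoxy)-3-(prop-2-en-1-yl)phenyl]ethan-1-ol | COCOc1cc(OC)c(CC=C)c(OCOC)c1CCO
F8 | step 16 | 2-[4-methoxy-2,6-bis(methoxymethoxy)-3-(prop-2-en-1-yl)phenyl]acetaldehyde | COCOc1cc(OC)c(CC=C)c(OCOC)c1CC=O
F9 | step 16 | 2-[4-methoxy-2,6-bis(methoxymethoxy)-3-(prop-2-en-1-yl)phenyl]acetic acid | COCOc1cc(OC)c(CC=C)c(OCOC)c1CC(=O)O
F10 | step 16 | prop-2-en-1-yl 2-[4-methoxy-2,6-bis(methoxymethoxy)-3-(prop-2-en-1-yl)phenyl]acetate | COCOc1cc(OC)c(CC=C)c(OCOC)c1CC(=O)OCC=C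
F11 | step 16 | lithium 2-[4-methoxy-2,6-bis(methoxymethoxy)-3-(prop-2-en-1-yl)phenyl]-1-(prop-2-en-1-yloxy)ethen-1-olate | C=CCOC(O[Li])=Cc1c(OCOC)cc(OC)c(CC=C)c1OCOC
F12 | step 16 | prop-2-en-1-yl 3-[4-(methoxymethoxy)-2-(prop-2-en-1-yloxy)phenyl]-2-[4-methoxy-2,6-bis(methoxymethoxy)-3-(prop-2-en-1-yl)phenyl]-3-oxopropanoate (racemic) | C=CCOC(=O)C(C(=O)c1ccc(OCOC)cc1OCC=C)c1c(OCOC)cc(OC)c(CC=C)c1OCOC
F13 | step 16 | 3-[2-hydroxy-4-(methoxymethoxy)phenyl]-2-[4-methoxy-2,6-bis(methoxymethoxy)-3-(prop-2-en-1-yl)phenyl]-3-oxopropanoic acid (racemic) | OC(=O)C(C(=O)c1ccc(OCOC)cc1O)c1c(OCOC)cc(OC)c(CC=C)c1OCOC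
F14 | step 16 | 1-[2-hydroxy-4-(methoxymethoxy)phenyl]-2-[4-methoxy-2,6-bis(methoxymethoxy)-3-(prop-2-en-1-yl)phenyl]ethan-1-one | COCOc1ccc(C(=O)Cc2c(OCOC)cc(OC)c(CC=C)c2OCOC)c(O)c1
F15 | step 16 | 3-(dimethylamino)-1-[2-hydroxy-4-(methoxymethoxy)phenyl]-2-[4-methoxy-2,6-bis(methoxymethoxy)-3-(prop-2-en-1-yl)phenyl]prop-2-en-1-one | CN(C)C=C(C(=O)c1ccc(OCOC)cc1O)c1c(OCOC)cc(OC)c(CC=C)c1OCOC
F16 | step 16 | 7-(methoxymethoxy)-3-[4-methoxy-2,6-bis(methoxymethoxy)-3-(prop-2-en-1-yl)phenyl]-4H-chromen-4-one | COCOc1ccc2c(c1)occ(-c1c(OCOC)cc(OC)c(CC=C)c1OCOC)c2=O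
F17 | step 16 | 3-[2,6-dihydroxy-4-methoxy-3-(prop-2-en-1-yl)phenyl]-7-hydroxy-4H-chromen-4-one | COc1cc(O)c(-c2coc3cc(O)ccc3c2=O)c(O)c1CC=C
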